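**Retrosynthetic overview**
1. Target 10 ⇒ 8 by global O-demethylation, the only protecting-group removal.
2. Key disconnection: the side-chain C1'–C2' bond. 8 ⇒ lithium dienolate 7 of 5,7-dimethoxy-2-methylchromone (6) + 1-iodotetracosane (3). This C1 + C24 vinylogous enolate alkylation replaces the usual acylation / Baker–Venkataraman / cyclodehydration with a C26 acid.
3. 6 ⇒ noreugenin 4 (O-methylation); 3 ⇒ tetracosan-1-ol 1 (Appel-type iodination).
4. Ring order: no ring is formed. The benzene and γ-pyranone rings are bought together in noreugenin and the chain is grown from its 2-methyl group.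

Assumption: the target has no stereocentre and no stereogenic double bond, so it is achiral and "single enantiomer" needs no stereocontrol; tetracosan-1-ol and noreugenin are taken as commercial.

**Route**

Step 1
Reactants: 1 tetracosan-1-ol
Product: 3 1-iodotetracosane, via tetracosyloxytriphenylphosphonium iodide 2 (not isolated)
Conditions: PPh3 (1.3 equiv), imidazole (1.5 equiv), I2 (1.3 equiv), toluene, 60 °C, 2 h
Reagents that add atoms: iodine, II
Why: Garegg–Samuelsson (Appel-type) iodination, in which the alcohol attacks in situ Ph3P–I+ to give alkoxyphosphonium iodide 2 and iodide then displaces Ph3P=O by SN2 at the primary carbon, with warm toluene keeping the waxy C24 substrate dissolved and no stereocentre involved.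

Step 2
Reactants: 4 noreugenin (5,7-dihydroxy-2-methylchromone)
Product: 6 5,7-dimethoxy-2-methylchromone, via 5-hydroxy-7-methoxy-2-methylchromone 5 (not isolated)
Conditions: MeI (5 equiv), K2CO3 (4 equiv), DMF, 50 °C, 16 h
Reagents that add atoms: iodomethane, CI
Why: Williamson O-methylation (SN2 on MeI), in which the free 7-OH reacts first to give 5 and excess MeI/K2CO3 in warm DMF then alkylates the hydrogen-bonded 5-OH, while the weak base leaves the 2-methyl group and the ring carbons untouched.

Step 3
Reactants: 6 5,7-dimethoxy-2-methylchromone; 3 1-iodotetracosane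
Product: 8 5,7-dimethoxy-2-pentacosylchromone, via lithium 5,7-dimethoxy-2-methylidene-2H-chromen-4-olate 7 (not isolated)
Conditions: LDA (commercial solution, 1.25 equiv), THF, −78 °C, 45 min (6, 1.3 equiv, added slowly to the base); then 3 (1.0 equiv) in THF/DMPU, −78 → 0 °C, 6 h; aq NH4Cl
Reagents that add atoms: none
Why: Lateral (vinylogous) lithiation of the 2-methyl group (pKa about 20, far more acidic than any aryl or OMe C–H) gives cross-conjugated dienolate 7, which undergoes SN2 γ-alkylation at the exocyclic carbon with the primary iodide because only attack there restores the aromatic γ-pyranone; adding 6 to the base avoids Michael self-condensation, the slight excess of dienolate over 3 suppresses double alkylation, and no stereocentre is created.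

Step 4
Reactants: 8 5,7-dimethoxy-2-pentacosylchromone
Product: 10 5,7-dihydroxy-2-pentacosylchromone, via 5,7-bis(dibromoboryloxy)-2-pentacosylchromone 9 (not isolated)
Conditions: BBr3 (6 equiv), CH2Cl2, −78 → 40 °C, 24 h; then H2O, 0 °C
Reagents that add atoms: none
Why: Lewis-acid aryl methyl ether cleavage, in which BBr3 complexes each OMe oxygen and bromide removes the methyl group by SN2 (the 5-OMe fastest, through chelation to C4=O) to give aryloxyborane 9 that water hydrolyses to the free phenols, while the chromone core and the saturated chain are inert to BBr3.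

**Compound list**
1 | tetracosan-1-ol | CCCCCCCCCCCCCCCCCCCCCCCCO | starting material
2 | tetracosyloxytriphenylphosphonium iodide | CCCCCCCCCCCCCCCCCCCCCCCCO[P+](c1ccccc1)(c1ccccc1)c1ccccc1.[I-] | intermediate
3 | 1-iodotetracosane | CCCCCCCCCCCCCCCCCCCCCCCCI | intermediate
4 | noreugenin (5,7-dihydroxy-2-methylchromone) | Cc1cc(=O)c2c(O)cc(O)cc2o1 | starting material
5 | 5-hydroxy-7-methoxy-2-methylchromone (eugenin) | Cc1cc(=O)c2c(O)cc(OC)cc2o1 | intermediate
6 | 5,7-dimethoxy-2-methylchromone | Cc1cc(=O)c2c(OC)cc(OC)cc2o1 | intermediate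
7 | lithium 5,7-dimethoxy-2-methylidene-2H-chromen-4-olate | C=C1C=C([O-])c2c(OC)cc(OC)cc2O1.[Li+] | intermediate
8 | 5,7-dimethoxy-2-pentacosylchromone | CCCCCCCCCCCCCCCCCCCCCCCCCc1cc(=O)c2c(OC)cc(OC)cc2o1 | intermediate
9 | 5,7-bis(dibromoboryloxy)-2-pentacosylchromone | CCCCCCCCCCCCCCCCCCCCCCCCCc1cc(=O)c2c(OB(Br)Br)cc(OB(Br)Br)cc2o1 | intermediate
10 | 5,7-dihydroxy-2-pentacosylchromone (CNP0174425.0, achiral) | CCCCCCCCCCCCCCCCCCCCCCCCCc1cc(=O)c2c(O)cc(O)cc2o1 | target

**Totals**
Total step count: 4.
Longest linear sequence: 3 steps (4 → 6 → 8 → 10); step 1 is a one-step side branch.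

**Three steps most likely to fail, with fallbacks**

Step 3 (highest risk). The C24 iodide is barely soluble cold, so the SN2 may be slower than Michael self-condensation of 7 with 6 or than double alkylation. The fallback replaces the SN2 by a carbonyl addition; it sets out from 6 (with 1 as the source of the C24 partner) and comes back at 8. Alcohol 1 is oxidised (TEMPO cat., PhI(OAc)2, CH2Cl2, rt) to tetracosanal F1. Dienolate 7, made from 6 as in step 3, adds to F1 at −78 °C in a vinylogous aldol reaction that is fast at a temperature where self-condensation is negligible, giving after NH4Cl quench racemic 2-(2-hydroxypentacosyl)-5,7-dimethoxychromone F2. Acid-catalysed dehydration (TsOH cat., toluene, reflux, Dean–Stark) gives the conjugated (E)-5,7-dimethoxy-2-(pentacos-1-en-1-yl)chromone F3 and removes the temporary stereocentre. Hydrogenation of the disubstituted side-chain alkene (H2 1 atm, Pd/C, EtOAc/THF, rt, stopped after 1 equiv) gives 8; the pyranone C2=C3 vinylogous ester reduces much more slowly.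

Step 4. The 7-OMe group may cleave incompletely, and forcing conditions may degrade the material. The fallback changes the protecting group to an acid-labile acetal; it sets out from 4 and comes back at 10. Noreugenin 4 with NaH and MOMCl (DMF, 0 °C → rt) gives 5,7-bis(methoxymethoxy)-2-methylchromone F4. LDA (THF, −78 °C) converts it into lithium 5,7-bis(methoxymethoxy)-2-methylidene-2H-chromen-4-olate F5, which is alkylated with 3 as in step 3 to 5,7-bis(methoxymethoxy)-2-pentacosylchromone F6. Mild acetal cleavage (3 M HCl, MeOH/THF, 50 °C) then gives 10 without any ether cleavage.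

Step 2. The second methylation at the chelated 5-OH may stall, or forcing it may cause C-methylation. The fallback leaves the 5-OH unprotected and uses a dianion; it sets out from 4, goes through 5 (now isolated, using MeI 1.1 equiv, K2CO3, acetone, rt) and comes back at 9. LDA (2.3 equiv, THF/DMPU, −78 °C) deprotonates first the 5-OH and then the 2-methyl group of 5 to give dilithium 7-methoxy-2-methylidene-2H-chromene-4,5-diolate F7. The chelated phenoxide is unreactive, so 3 alkylates the dienolate carbon to give 5-hydroxy-7-methoxy-2-pentacosylchromone F8. BBr3 (4 equiv, CH2Cl2) cleaves the single remaining methyl ether and converts F8 into 9, which water hydrolyses to 10.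

**Further compounds**
F1 | step 3 | tetracosanal | CCCCCCCCCCCCCCCCCCCCCCCC=O
F2 | step 3 | 2-(2-hydroxypentacosyl)-5,7-dimethoxychromone (racemic) | CCCCCCCCCCCCCCCCCCCCCCCC(O)Cc1cc(=O)c2c(OC)cc(OC)cc2o1
F3 | step 3 | (E)-5,7-dimethoxy-2-(pentacos-1-en-1-yl)chromone | CCCCCCCCCCCCCCCCCCCCCCC/C=C/c1cc(=O)c2c(OC)cc(OC)cc2o1
F4 | step 4 | 5,7-bis(methoxymethoxy)-2-methylchromone | Cc1cc(=O)c2c(OCOC)cc(OCOC)cc2o1
F5 | step 4 | lithium 5,7-bis(methoxymethoxy)-2-methylidene-2H-chromen-4-olate | C=C1C=C([O-])c2c(OCOC)cc(OCOC)cc2O1.[Li+]
F6 | step 4 | 5,7-bis(methoxymethoxy)-2-pentacosylchromone | CCCCCCCCCCCCCCCCCCCCCCCCCc1cc(=O)c2c(OCOC)cc(OCOC)cc2o1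
F7 | step 2 | dilithium 7-methoxy-2-methylidene-2H-chromene-4,5-diolate | C=C1C=C([O-])c2c([O-])cc(OC)cc2O1.[Li+].[Li+]
F8 | step 2 | 5-hydroxy-7-methoxy-2-pentacosylchromone | CCCCCCCCCCCCCCCCCCCCCCCCCc1cc(=O)c2c(O)cc(OC)cc2o1
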